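**Plan** (target numbered as a 3,7-dioxabicyclo[3.3.0]octane: C1 carbinol, C2 and C6 benzylic, C4 and C8 methylene, C5 ring-fusion CH)
1. Retrosynthesis: remove the benzyl ethers, take the C8 methylene back to a lactone carbonyl, then cut C1–C2 and C4–C5 together.
2. This double cut opens ring A (C1, C2, O3, C4, C5) into a carbonyl ylide C2–O3–C4 (ArCH=O⁺–CH2⁻, from O-benzylvanillin and Me3SiCH2OH) and the C1=C5 bond of an (S)-3-acetoxy-5-aryl-2(5H)-furanone (ring B: C1, C5, C6, O7, C8).
3. Enabling feature: ring A holds an aryl-CH–O–CH2 triad (C2, O3, C4) bridging the two ring-fusion carbons, and ring B puts C8 next to the oxygen-bearing C1; with C8 as a lactone carbonyl, C1=C5 is an electron-poor alkene that already carries the C1 oxygen.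
4. The butenolide goes back to the enol of an α-keto lactone, then to an α-methylene lactone, then to a chromium-catalysed asymmetric 2-(ethoxycarbonyl)allylation of the same aldehyde.
5. Forward: ring B (lactone) first, ring A in the cycloaddition, then lactone → lactol → ether and release of the phenols.
6. Stereochemistry: C6 from the catalyst in step 1; C1, C5 and C2 relayed from it in the one cycloaddition (anti to the C6 aryl, exo).

Key step: step 6

Assumption: in step 1 the ligand antipode is the one whose sense of induction gives the S carbinol; the aldehyde, the bromomethyl acrylate and (trimethylsilyl)methanol are taken as purchased.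

**Step 1**
Reactants: 1 4-(benzyloxy)-3-methoxybenzaldehyde; 2 ethyl 2-(bromomethyl)acrylate
Product: 5 (S)-5-[4-(benzyloxy)-3-methoxyphenyl]-3-methylidenedihydrofuran-2(3H)-one, via trimethylsilyl ether 3 (not isolated), via hydroxy ester 4 (not isolated)
Conditions: CrCl2 (10 mol %), chiral 1,8-bis(oxazolin-2-yl)carbazole ligand (12 mol %), Mn powder, Me3SiCl, iPr2NEt (cat.), THF, rt; 0.5 M aq. citric acid; then PPTS (cat.), toluene, 60 °C
Reagents that add atoms: none
Why: Chromium-catalysed asymmetric Nozaki–Hiyama–Kishi-type 2-(alkoxycarbonyl)allylation of an aromatic aldehyde, in which the ligand-bound allylchromium species adds to one enantiotopic face of 1 to set the future C6 as S, Me3SiCl turns the catalyst over, and the released γ-hydroxy ester lactonises without touching the new stereocentre.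

**Step 2**
Reactants: 5 (S)-5-[4-(benzyloxy)-3-methoxyphenyl]-3-methylidenedihydrofuran-2(3H)-one
Product: 7 (S)-5-[4-(benzyloxy)-3-methoxyphenyl]-3-hydroxyfuran-2(5H)-one, via keto lactone 6 (not isolated)
Conditions: O3, CH2Cl2, −78 °C (Sudan Red 7B as end-point indicator); then Me2S, −78 °C → rt
Reagents that add atoms: ozone, [O-][O+]=O
Why: Ozonolysis of the exocyclic 1,1-disubstituted alkene, titrated to the indicator end point to spare the dialkoxyarene, should give the α-keto lactone, which rests as its conjugated enol (an isotetronic acid) with the benzylic stereocentre untouched.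

**Step 3**
Reactants: 7 (S)-5-[4-(benzyloxy)-3-methoxyphenyl]-3-hydroxyfuran-2(5H)-one
Product: 8 (S)-5-[4-(benzyloxy)-3-methoxyphenyl]-2-oxo-2,5-dihydrofuran-3-yl acetate
Conditions: Ac2O, pyridine, CH2Cl2, 0 °C
Reagents that add atoms: acetic anhydride, CC(=O)OC(C)=O
Why: O-acylation of the acidic enol hydroxyl under weak-base conditions (no stronger amine, to avoid deprotonation at the benzylic γ-position) should give the enol acetate, an α-acyloxy acrylate-type alkene that stays electron-poor.

**Step 4**
Reactants: 1 4-(benzyloxy)-3-methoxybenzaldehyde; 9 (trimethylsilyl)methanol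
Product: 10 4-(benzyloxy)-3-methoxybenzaldehyde bis[(trimethylsilyl)methyl] acetal
Conditions: 9 (2.5 equiv), PPTS (cat.), benzene, reflux, azeotropic removal of water
Reagents that add atoms: none
Why: Acid-catalysed acetalisation of an aromatic aldehyde with a primary alcohol, driven by removal of water.

**Step 5**
Reactants: 10 4-(benzyloxy)-3-methoxybenzaldehyde bis[(trimethylsilyl)methyl] acetal
Product: 11 {[(4-(benzyloxy)-3-methoxyphenyl)(chloro)methoxy]methyl}trimethylsilane (racemic α-chloro ether)
Conditions: AcCl (1.05 equiv), CH2Cl2, 0 °C → rt; volatiles removed, crude 11 used at once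
Reagents that add atoms: acetyl chloride, CC(Cl)=O
Why: Acetal–acyl chloride exchange, the standard route to α-chlorobenzyl ethers: acylation of one alkoxy group ionises the electron-rich benzylic acetal and chloride captures the oxocarbenium ion.

**Step 6**
Reactants: 8 (S)-5-[4-(benzyloxy)-3-methoxyphenyl]-2-oxo-2,5-dihydrofuran-3-yl acetate; 11 {[(4-(benzyloxy)-3-methoxyphenyl)(chloro)methoxy]methyl}trimethylsilane
Product: 13 (3S,3aR,6R,6aR)-3,6-bis[4-(benzyloxy)-3-methoxyphenyl]-1-oxotetrahydro-1H,3H-furo[3,4-c]furan-6a-yl acetate, via carbonyl ylide 12 (not isolated)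
Conditions: CsF (2.5 equiv, added in portions), 11 (2 equiv), MeCN, 0 °C → rt
Reagents that add atoms: none
Why: Fluoride removes the silyl group from 11 (or from its ion pair, the p-alkoxy-stabilised oxocarbenium chloride) in a 1,3-elimination that gives the non-stabilised carbonyl ylide 12 (C2–O3–C4), which adds across C1=C5 of 8 in a concerted, asynchronous, suprafacial [3+2] cycloaddition; the closest known reaction types are the fluoride-triggered generation of carbonyl ylides from α-chloroalkyl (trimethylsilyl)methyl ethers with cycloaddition to α,β-unsaturated esters, and the anti-selective dipolar cycloadditions of 5-substituted 2(5H)-furanones. Ring A (C1, C2, O3, C4, C5) is closed by this intermolecular cycloaddition itself, both C–C bonds arising in one event, and its cis fusion to the lactone ring follows from the ring-held Z alkene. Regiochemistry: the unsubstituted methylene terminus has the larger HOMO coefficient and joins the β-carbon C5, while the benzylic terminus, which carries the cationic character, joins the enolate-like α-carbon C1; the lactone carbonyl (future C8) secures this polarisation, and an acetoxy group, unlike an alkoxy group, does not cancel it. C1 and C5 are set by approach of the ylide to the butenolide face anti to the C6 aryl group, the only stereocentre present. C2 is set by the aryl-out (E) geometry of the ylide combined with exo approach, in which the ylide oxygen and aryl group lie over the small acetoxy oxygen on the convex side and not over the lactone ring, so that the aryl group ends cis to the C1 oxygen. The step thus needs regio-, facial and exo selectivity, and keeping free fluoride low (portionwise CsF, excess 11) protects the enol acetate and the acidic benzylic C6–H.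

**Step 7**
Reactants: 13 (3S,3aR,6R,6aR)-3,6-bis[4-(benzyloxy)-3-methoxyphenyl]-1-oxotetrahydro-1H,3H-furo[3,4-c]furan-6a-yl acetate
Product: 14 (3S,3aR,6R,6aR)-3,6-bis[4-(benzyloxy)-3-methoxyphenyl]tetrahydro-1H,3H-furo[3,4-c]furan-1,6a-diol (lactol, both anomers at C1 of this name)
Conditions: iBu2AlH (4 equiv), CH2Cl2, −78 °C; MeOH, then aq. potassium sodium tartrate
Reagents that add atoms: none
Why: Half-reduction of a γ-lactone by iBu2AlH stops at the aluminium lactolate at −78 °C, and the same reagent cleaves the tertiary acetate reductively, so the ring-fusion hydroxyl is unveiled in the same operation; the new lactol centre is a mixture that is erased in step 8.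

**Step 8**
Reactants: 14 the lactol
Product: 15 (1S,2R,5R,6S)-2,6-bis[4-(benzyloxy)-3-methoxyphenyl]-3,7-dioxabicyclo[3.3.0]octan-1-ol
Conditions: Et3SiH (5 equiv), BF3·OEt2 (2 equiv), CH2Cl2, −78 → −40 °C; aq. NaHCO3
Reagents that add atoms: none
Why: Ionic hydrogenation of a lactol: BF3 ionises the lactol to the cyclic oxocarbenium ion and Et3SiH reduces it to the C8 methylene, the low temperature being chosen so that the benzylic C–O bonds at C2 and C6 do not ionise and keep their configuration.

**Step 9**
Reactants: 15 (1S,2R,5R,6S)-2,6-bis[4-(benzyloxy)-3-methoxyphenyl]-3,7-dioxabicyclo[3.3.0]octan-1-ol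
Product: 16 8-hydroxypinoresinol, (1S,2R,5R,6S)-2,6-bis(4-hydroxy-3-methoxyphenyl)-3,7-dioxabicyclo[3.3.0]octan-1-ol
Conditions: H2 (1 atm), 10% Pd/C, EtOAc, rt, stopped at full conversion of 15
Reagents that add atoms: none
Why: Hydrogenolysis of aryl benzyl ethers, which should be much faster than hydrogenolysis of the ring benzylic C–O bonds at atmospheric pressure in a non-protic solvent; no stereocentre is involved.

**Compound list**
1 | 4-(benzyloxy)-3-methoxybenzaldehyde (O-benzylvanillin) | O=Cc1ccc(OCc2ccccc2)c(OC)c1 | starting material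
2 | ethyl 2-(bromomethyl)acrylate | C=C(CBr)C(=O)OCC | starting material
3 | ethyl (S)-4-[4-(benzyloxy)-3-methoxyphenyl]-2-methylidene-4-[(trimethylsilyl)oxy]butanoate (formed in situ) | CCOC(=O)C(=C)C[C@H](O[Si](C)(C)C)c1ccc(OCc2ccccc2)c(OC)c1 | intermediate
4 | ethyl (S)-4-[4-(benzyloxy)-3-methoxyphenyl]-4-hydroxy-2-methylidenebutanoate (formed in situ) | CCOC(=O)C(=C)C[C@H](O)c1ccc(OCc2ccccc2)c(OC)c1 | intermediate
5 | (S)-5-[4-(benzyloxy)-3-methoxyphenyl]-3-methylidenedihydrofuran-2(3H)-one | C=C1C[C@@H](c2ccc(OCc3ccccc3)c(OC)c2)OC1=O | intermediate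
6 | (S)-5-[4-(benzyloxy)-3-methoxyphenyl]dihydrofuran-2,3-dione (keto tautomer, formed in situ) | O=C1C[C@@H](c2ccc(OCc3ccccc3)c(OC)c2)OC1=O | intermediate
7 | (S)-5-[4-(benzyloxy)-3-methoxyphenyl]-3-hydroxyfuran-2(5H)-one | OC1=C[C@@H](c2ccc(OCc3ccccc3)c(OC)c2)OC1=O | intermediate
8 | (S)-5-[4-(benzyloxy)-3-methoxyphenyl]-2-oxo-2,5-dihydrofuran-3-yl acetate | CC(=O)OC1=C[C@@H](c2ccc(OCc3ccccc3)c(OC)c2)OC1=O | intermediate
9 | (trimethylsilyl)methanol | C[Si](C)(C)CO | starting material
10 | 4-(benzyloxy)-3-methoxybenzaldehyde bis[(trimethylsilyl)methyl] acetal | COc1cc(C(OC[Si](C)(C)C)OC[Si](C)(C)C)ccc1OCc1ccccc1 | intermediate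
11 | {[(4-(benzyloxy)-3-methoxyphenyl)(chloro)methoxy]methyl}trimethylsilane (racemic, used crude) | COc1cc(C(Cl)OC[Si](C)(C)C)ccc1OCc1ccccc1 | intermediate
12 | carbonyl ylide, (E)-[4-(benzyloxy)-3-methoxybenzylidene]oxonium methylide (formed in situ) | [CH2-]/[O+]=C/c1ccc(OCc2ccccc2)c(OC)c1 | intermediate
13 | (3S,3aR,6R,6aR)-3,6-bis[4-(benzyloxy)-3-methoxyphenyl]-1-oxotetrahydro-1H,3H-furo[3,4-c]furan-6a-yl acetate (cis-fused, both aryl groups exo, C6 aryl cis to the acetoxy group) | COc1cc([C@H]2OC(=O)[C@]3(OC(C)=O)[C@@H](c4ccc(OCc5ccccc5)c(OC)c4)OC[C@H]23)ccc1OCc1ccccc1 | intermediate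
14 | (3S,3aR,6R,6aR)-3,6-bis[4-(benzyloxy)-3-methoxyphenyl]tetrahydro-1H,3H-furo[3,4-c]furan-1,6a-diol (lactol, anomeric mixture) | COc1cc([C@H]2OC(O)[C@]3(O)[C@@H](c4ccc(OCc5ccccc5)c(OC)c4)OC[C@H]23)ccc1OCc1ccccc1 | intermediate
15 | (1S,2R,5R,6S)-2,6-bis[4-(benzyloxy)-3-methoxyphenyl]-3,7-dioxabicyclo[3.3.0]octan-1-ol | COc1cc([C@H]2OC[C@]3(O)[C@@H](c4ccc(OCc5ccccc5)c(OC)c4)OC[C@H]23)ccc1OCc1ccccc1 | intermediate
16 | 8-hydroxypinoresinol, (1S,2R,5R,6S)-2,6-bis(4-hydroxy-3-methoxyphenyl)-3,7-dioxabicyclo[3.3.0]octan-1-ol | COc1cc([C@H]2OC[C@]3(O)[C@@H](c4ccc(O)c(OC)c4)OC[C@H]23)ccc1O | target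

**Total step count:** 9. **Longest linear sequence:** 7 (steps 1, 2, 3, 6, 7, 8, 9).

**Steps most likely to fail**

Step 6. Several processes may go wrong.
- The short-lived ylide may close to the aryl oxirane or dimerise faster than it adds to a trisubstituted alkene.
- Fluoride may transfer the acyl group off the activated enol acetate.
- Fluoride or the ylide may deprotonate the benzylic γ-position, eroding enantiomeric purity.
- The addition may leak to the reversed regiochemistry or to endo approach.

The fallback sets out from 1, uses 11, and returns at 14; it puts the C1 oxygen in after the cycloaddition, so the dipolarophile is the unhindered parent butenolide with no acyl group. Zinc alkynylide addition of methyl propiolate to 1 (Me2Zn, ProPhenol ligand antipode giving the R alcohol, toluene, 0 °C) should give methyl (R)-4-[4-(benzyloxy)-3-methoxyphenyl]-4-hydroxybut-2-ynoate F1. Semihydrogenation (H2, Pd/CaCO3 poisoned with Pb(OAc)2, quinoline, EtOAc) should give methyl (S,Z)-4-[4-(benzyloxy)-3-methoxyphenyl]-4-hydroxybut-2-enoate F2, which should lactonise on standing or with PPTS to (S)-5-[4-(benzyloxy)-3-methoxyphenyl]furan-2(5H)-one F3. Under the conditions of step 6, F3 and 11 should give the cis-fused lactone (3S,3aR,6S,6aS)-3,6-bis[4-(benzyloxy)-3-methoxyphenyl]tetrahydro-1H,3H-furo[3,4-c]furan-1-one F4; the hydrogen at the α-carbon leaves the exo approach open. Enolisation at the ring fusion (KN(SiMe3)2, THF, −78 °C) and oxidation with 2-(phenylsulfonyl)-3-phenyloxaziridine should hydroxylate the convex face, necessarily with retention of the cis fusion, to give (3S,3aR,6R,6aR)-3,6-bis[4-(benzyloxy)-3-methoxyphenyl]-6a-hydroxytetrahydro-1H,3H-furo[3,4-c]furan-1-one F5. The ring C–O bond β to the enolate lies near its nodal plane, which should disfavour β-elimination. iBu2AlH (CH2Cl2, −78 °C) should then give 14.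

Step 8. BF3 may ionise the p-alkoxybenzylic C2–O3 or C6–O7 bonds in competition with the lactol, whose ionisation is slowed by the adjacent C1 hydroxyl; this would cause epimerisation or reductive ring opening. The fallback sets out from 14 and returns at 15, replacing the cationic reduction by a radical one. Phosphine–disulfide thioacetalisation (PhSSPh, Bu3P, THF, rt) should give (3S,3aR,6R,6aR)-3,6-bis[4-(benzyloxy)-3-methoxyphenyl]-1-(phenylthio)tetrahydro-1H,3H-furo[3,4-c]furan-6a-ol F6. Bu3SnH with AIBN (toluene, 80 °C) should then replace the C–S bond by C–H through the α-oxy radical, under neutral conditions that leave the benzylic ethers alone, to give 15.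

Step 2. Ozone may attack the electron-rich dialkoxyarene at a rate comparable with the electron-poor acrylate-type alkene. The fallback sets out from 5 and returns at 7, splitting the cleavage into osmylation and glycol fission. OsO4 (cat.) with N-methylmorpholine N-oxide (acetone–water) should give (5S)-5-[4-(benzyloxy)-3-methoxyphenyl]-3-hydroxy-3-(hydroxymethyl)dihydrofuran-2(3H)-one F7 (C3 epimers, immaterial). NaIO4 (THF–water, 0 °C) should cleave the glycol to 6, which enolises to 7.

**Further compounds**
F1 | step 6 | methyl (R)-4-[4-(benzyloxy)-3-methoxyphenyl]-4-hydroxybut-2-ynoate | COC(=O)C#C[C@H](O)c1ccc(OCc2ccccc2)c(OC)c1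
F2 | step 6 | methyl (S,Z)-4-[4-(benzyloxy)-3-methoxyphenyl]-4-hydroxybut-2-enoate | COC(=O)/C=C\[C@H](O)c1ccc(OCc2ccccc2)c(OC)c1
F3 | step 6 | (S)-5-[4-(benzyloxy)-3-methoxyphenyl]furan-2(5H)-one | O=C1C=C[C@@H](c2ccc(OCc3ccccc3)c(OC)c2)O1
F4 | step 6 | (3S,3aR,6S,6aS)-3,6-bis[4-(benzyloxy)-3-methoxyphenyl]tetrahydro-1H,3H-furo[3,4-c]furan-1-one | COc1cc([C@H]2OC(=O)[C@@H]3[C@@H](c4ccc(OCc5ccccc5)c(OC)c4)OC[C@H]23)ccc1OCc1ccccc1
F5 | step 6 | (3S,3aR,6R,6aR)-3,6-bis[4-(benzyloxy)-3-methoxyphenyl]-6a-hydroxytetrahydro-1H,3H-furo[3,4-c]furan-1-one | COc1cc([C@H]2OC(=O)[C@]3(O)[C@@H](c4ccc(OCc5ccccc5)c(OC)c4)OC[C@H]23)ccc1OCc1ccccc1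
F6 | step 8 | (3S,3aR,6R,6aR)-3,6-bis[4-(benzyloxy)-3-methoxyphenyl]-1-(phenylthio)tetrahydro-1H,3H-furo[3,4-c]furan-6a-ol | COc1cc([C@H]2OC(Sc6ccccc6)[C@]3(O)[C@@H](c4ccc(OCc5ccccc5)c(OC)c4)OC[C@H]23)ccc1OCc1ccccc1
F7 | step 2 | (5S)-5-[4-(benzyloxy)-3-methoxyphenyl]-3-hydroxy-3-(hydroxymethyl)dihydrofuran-2(3H)-one | OCC1(O)C[C@@H](c2ccc(OCc3ccccc3)c(OC)c2)OC1=O
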